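**Retrosynthetic overview** (isochromene numbering O2, C1, C3, C4, C4a, C5–C8, C8a for the quinone methide half; primes for the isochroman half)

1. The C7–CH2–C7' bridge is cut into ortho-quinone methide 17 (from Mannich base 16, right half) and vinylogous acid 14 (left half). Since 15 comes from 14 by hydride addition at C1, one monomer serves both halves.
2. The pyranoid ring of 14 is closed last, by an orthoformate carbon (C1) delivered from the side-chain oxygen to C8a of resorcinol monoether 11.
3. The carbocycle of 11 (C4a, C5, C6, C7, C8, C8a) comes from cyclobutenone 5 and ethoxyacetylene by benzannulation, a two-carbon ring expansion. C6(=O), C5(Me), C4a and C8a are the four-membered ring; C7 and C8(O) are the alkyne carbons inserted between C6 and C8a.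
4. Enabling feature: in the left carbocycle the oxygens on C6 and C8 are meta and flank unsubstituted C7, and C8a bears no oxygen. That is the pattern a ketene carbonyl plus an ynol ether delivers, and it leaves C7–H and C8a–H free for the three one-carbon links (C1, C1', bridge).
5. Cyclobutenone 5 comes from alkyne 3 by keteniminium [2+2]; both stereocentres come from (2S,3S)-2,3-dimethyloxirane (acetylide opening, then Mitsunobu inversion). Ring order: cyclobutenone, benzenoid carbocycle, pyranoid ring, then reduction of one copy and union.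

Key step: step 4

Remark: (2S,3S)-2,3-dimethyloxirane is taken as a purchasable starting material (otherwise two known steps from (2S,3S)-butane-2,3-diol).
Remark: 14 and 18 are written as the 6-hydroxy-8-oxo tautomer of the target SMILES; hydrolysis of 13 first gives the 8-hydroxy-6-oxo tautomer of the same compound.
Remark: 4, 5, 7, 9 and 12 each carry one uncontrolled ring carbon (written without descriptor); it becomes sp2 later in the route.

Step 1
Reactants: 1 (2S,3S)-2,3-dimethyloxirane
Product: 2 (2S,3S)-3-methylpent-4-yn-2-ol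
Conditions: LiC≡CH·H2NCH2CH2NH2 (1.5 equiv), DMSO, 20 °C; then H2O
Reagents that add atoms: lithium acetylide ethylenediamine complex, LiC≡CH·H2NCH2CH2NH2, [Li+].[C-]#C.NCCN
Why: Epoxide alkynylation by SN2 opening should invert the attacked carbon and retain the carbinol carbon, so the C2-symmetric (2S,3S) epoxide (both carbons equivalent) gives the syn (2S,3S) alkynol.

Step 2
Reactants: 2 (2S,3S)-3-methylpent-4-yn-2-ol
Product: 3 (2R,3S)-3-methylpent-4-yn-2-yl 4-nitrobenzoate
Conditions: 4-O2NC6H4CO2H, PPh3, DIAD, THF, 0 °C to rt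
Reagents that add atoms: 4-nitrobenzoic acid, OC(=O)c1ccc(cc1)[N+](=O)[O-]
Why: Mitsunobu esterification should invert the carbinol centre (S to R), which sets the anti relationship needed for the trans-3,4-dimethyl pyran rings and leaves an electron-poor ester as protecting group.

Step 3
Reactants: 3 (2R,3S)-3-methylpent-4-yn-2-yl 4-nitrobenzoate
Product: 5 (2R,3S)-3-(4-methyl-3-oxocyclobut-1-en-1-yl)butan-2-yl 4-nitrobenzoate as a mixture of epimers at ring C4, via cyclobuteniminium triflate 4 (not isolated)
Conditions: EtCONMe2, Tf2O, CH2Cl2, −20 °C; then 3, 2,4,6-collidine, ClCH2CH2Cl, 80 °C; then H2O, rt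
Reagents that add atoms: N,N-dimethylpropanamide, CCC(=O)N(C)C; water, O
Why: In this keteniminium–alkyne [2+2] cycloaddition the terminal alkyne carbon should attack the central carbon of the keteniminium ion made in the flask, so the branched substituent ends on ring C3 and hydrolysis of iminium 4 gives the cyclobutenone; the new ring C4 centre is not controlled and is erased in step 4.

Step 4
Reactants: 5 (2R,3S)-3-(4-methyl-3-oxocyclobut-1-en-1-yl)butan-2-yl 4-nitrobenzoate
Product: 10 (2R,3S)-3-(5-ethoxy-3-hydroxy-2-methylphenyl)butan-2-yl 4-nitrobenzoate, via vinylketene 6 (not isolated), via 4-alkenyl-3-ethoxycyclobutenone 7 (not isolated), via dienylketene 8 (not isolated), via cyclohexa-2,4-dienone 9 (not isolated)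
Conditions: HC≡COEt (3 equiv, solution in hexanes), toluene, sealed tube, 80 °C then 110 °C
Reagents that add atoms: ethoxyacetylene, CCOC#C
Why: Danheiser benzannulation: thermal four-electron electrocyclic opening of 5 gives vinylketene 6, which undergoes regiospecific [2+2] cycloaddition with the ynol ether (its nucleophilic CH carbon bonds to the ketene carbonyl carbon, the OEt-bearing carbon to the ketene alpha carbon) to give 7; a second four-electron opening gives dienylketene 8, six-electron electrocyclisation gives dienone 9, and tautomerisation gives phenol 10. The closest known reaction type is the aromatic annulation of 3-alkyl and ring-substituted cyclobutenones with alkoxy- and siloxyalkynes. The six-membered carbocycle is closed by disrotatory six-electron electrocyclisation that re-forms the former C1–C4 bond of the cyclobutenone after the two alkyne carbons (future C7 and C8) have been inserted between C1 and C2, a net two-carbon ring expansion; the four-membered ring of 7 is closed by the [2+2] step and opened again. No stereocentre is created: the two side-chain stereocentres lie outside every pericyclic array and are not enolisable under neutral thermal conditions, and the ring C4 epimers of 5 converge because that carbon becomes aromatic C5. The step needs [2+2] regioselectivity and capture of the ketene by the alkyne instead of by a nucleophile or a second ketene; the first follows from the polarisation of ethoxyacetylene, the second from ester protection of the alcohol and an excess of the volatile alkyne in a closed vessel.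

Step 5
Reactants: 10 (2R,3S)-3-(5-ethoxy-3-hydroxy-2-methylphenyl)butan-2-yl 4-nitrobenzoate
Product: 11 (2R,3S)-3-(5-ethoxy-3-hydroxy-2-methylphenyl)butan-2-ol
Conditions: K2CO3 (cat.), MeOH, rt
Reagents that add atoms: none
Why: Base-catalysed transesterification (methanolysis) of the activated 4-nitrobenzoate should free the secondary alcohol without touching either stereocentre.

Step 6
Reactants: 11 (2R,3S)-3-(5-ethoxy-3-hydroxy-2-methylphenyl)butan-2-ol
Product: 14 (3R,4S)-6-hydroxy-3,4,5-trimethyl-3,4-dihydro-8H-isochromen-8-one (decarboxycitrinin), via 1-ethoxyisochroman acetal 12 (not isolated), via 8-ethoxy quinone methide 13 (not isolated)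
Conditions: HC(OEt)3 (1.5 equiv), CF3CO2H, CH2Cl2, 0 °C to rt; evaporate; then 1 M aq HCl, THF, 50 °C
Reagents that add atoms: triethyl orthoformate, CCOC(OCC)OCC; water, O
Why: Alcohol–orthoformate exchange should give an alkoxycarbenium ion that closes onto C8a (ortho to OEt, para to OH) in an oxa-Pictet–Spengler-type cyclisation at the formate oxidation level, loss of ethanol from acetal 12 gives para-quinone methide 13, and acid hydrolysis of its vinylogous ester gives 14, the ethyl ether having kept C7 from reacting with the orthoformate.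

Step 7
Reactants: 14 (3R,4S)-6-hydroxy-3,4,5-trimethyl-3,4-dihydro-8H-isochromen-8-one
Product: 15 (3R,4S)-3,4,5-trimethyl-3,4-dihydro-1H-isochromene-6,8-diol
Conditions: Et3SiH, CF3CO2H, CH2Cl2, 0 °C to rt
Reagents that add atoms: none
Why: In this ionic hydrogenation O-protonation of 14 should give a 2-benzopyrylium ion that accepts hydride from the silane at C1 and so restores the aromatic ring.

Step 8
Reactants: 15 (3R,4S)-3,4,5-trimethyl-3,4-dihydro-1H-isochromene-6,8-diol
Product: 16 (3R,4S)-7-[(dimethylamino)methyl]-3,4,5-trimethyl-3,4-dihydro-1H-isochromene-6,8-diol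
Conditions: aq CH2O, aq Me2NH, EtOH, 0 °C to rt
Reagents that add atoms: formaldehyde, C=O; dimethylamine, CNC
Why: The phenolic Mannich reaction can only occur at C7, the single unsubstituted ring position of 15, flanked by both hydroxyl groups.

Step 9
Reactants: 16 (3R,4S)-7-[(dimethylamino)methyl]-3,4,5-trimethyl-3,4-dihydro-1H-isochromene-6,8-diol; 14 (3R,4S)-6-hydroxy-3,4,5-trimethyl-3,4-dihydro-8H-isochromen-8-one
Product: 18 dicitrinone I, via ortho-quinone methide 17 (not isolated)
Conditions: 14 (1.1 equiv), 1,4-dioxane, 80 °C, N2 stream; work-up at pH 4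
Reagents that add atoms: none
Why: Thermal loss of dimethylamine from the ortho-hydroxybenzylamine, helped by proton transfer from the vinylogous acid, should give ortho-quinone methide 17, which is captured by Michael addition of C7 of 14 (its only nucleophilic carbon) and rearomatises to the methylene-bridged product.

**Compound list**

1 | (2S,3S)-2,3-dimethyloxirane (trans-2,3-epoxybutane) | C[C@@H]1O[C@H]1C | starting material
2 | (2S,3S)-3-methylpent-4-yn-2-ol | O[C@@H](C)[C@H](C#C)C | intermediate
3 | (2R,3S)-3-methylpent-4-yn-2-yl 4-nitrobenzoate | O=C(O[C@H](C)[C@H](C#C)C)c1ccc(cc1)[N+](=O)[O-] | intermediate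
4 | N,N-dimethyl-4-methyl-3-[(2S,3R)-3-(4-nitrobenzoyloxy)butan-2-yl]cyclobut-2-en-1-iminium triflate | O=C(O[C@H](C)[C@H](C1=CC(=[N+](C)C)C1C)C)c1ccc(cc1)[N+](=O)[O-].[O-]S(=O)(=O)C(F)(F)F | intermediate (not isolated)
5 | (2R,3S)-3-(4-methyl-3-oxocyclobut-1-en-1-yl)butan-2-yl 4-nitrobenzoate | O=C(O[C@H](C)[C@H](C1=CC(=O)C1C)C)c1ccc(cc1)[N+](=O)[O-] | intermediate
6 | (2R,3S)-3-(1-oxopenta-1,3-dien-3-yl)butan-2-yl 4-nitrobenzoate (vinylketene) | O=C(O[C@H](C)[C@H](C(C=C=O)=CC)C)c1ccc(cc1)[N+](=O)[O-] | intermediate (not isolated)
7 | (2R,3S)-3-[1-(2-ethoxy-4-oxocyclobut-2-en-1-yl)prop-1-en-1-yl]butan-2-yl 4-nitrobenzoate | O=C(O[C@H](C)[C@H](C(=CC)C1C(=O)C=C1OCC)C)c1ccc(cc1)[N+](=O)[O-] | intermediate (not isolated)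
8 | (2R,3S)-3-(5-ethoxy-7-oxohepta-2,4,6-trien-3-yl)butan-2-yl 4-nitrobenzoate (dienylketene) | O=C(O[C@H](C)[C@H](C(=CC)C=C(OCC)C=C=O)C)c1ccc(cc1)[N+](=O)[O-] | intermediate (not isolated)
9 | (2R,3S)-3-(3-ethoxy-6-methyl-5-oxocyclohexa-1,3-dien-1-yl)butan-2-yl 4-nitrobenzoate | O=C(O[C@H](C)[C@H](C1=CC(OCC)=CC(=O)C1C)C)c1ccc(cc1)[N+](=O)[O-] | intermediate (not isolated)
10 | (2R,3S)-3-(5-ethoxy-3-hydroxy-2-methylphenyl)butan-2-yl 4-nitrobenzoate | O=C(O[C@H](C)[C@H](c1cc(OCC)cc(O)c1C)C)c1ccc(cc1)[N+](=O)[O-] | intermediate
11 | (2R,3S)-3-(5-ethoxy-3-hydroxy-2-methylphenyl)butan-2-ol | O[C@H](C)[C@H](c1cc(OCC)cc(O)c1C)C | intermediate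
12 | (3R,4S)-1,8-diethoxy-3,4,5-trimethyl-3,4-dihydro-1H-isochromen-6-ol (C1 epimers) | CCOc1cc(O)c(C)c2c1C(OCC)O[C@H](C)[C@H]2C | intermediate (not isolated)
13 | (3R,4S)-8-ethoxy-3,4,5-trimethyl-3,4-dihydro-6H-isochromen-6-one | CCOC1=CC(=O)C(C)=C2C1=CO[C@H](C)[C@H]2C | intermediate (not isolated)
14 | (3R,4S)-6-hydroxy-3,4,5-trimethyl-3,4-dihydro-8H-isochromen-8-one (decarboxycitrinin) | CC1=C2C(=CO[C@H](C)[C@H]2C)C(=O)C=C1O | intermediate
15 | (3R,4S)-3,4,5-trimethyl-3,4-dihydro-1H-isochromene-6,8-diol | Oc1cc(O)c(C)c2c1CO[C@H](C)[C@H]2C | intermediate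
16 | (3R,4S)-7-[(dimethylamino)methyl]-3,4,5-trimethyl-3,4-dihydro-1H-isochromene-6,8-diol | CN(C)Cc1c(O)c(C)c2c(c1O)CO[C@H](C)[C@H]2C | intermediate
17 | (3R,4S)-8-hydroxy-3,4,5-trimethyl-7-methylidene-3,4-dihydro-1H-isochromen-6(7H)-one | C=C1C(=O)C(C)=C2C(=C1O)CO[C@H](C)[C@H]2C | intermediate (not isolated)
18 | dicitrinone I | CC1=C2C(=CO[C@H](C)[C@H]2C)C(=O)C(Cc2c(O)c(C)c3c(c2O)CO[C@H](C)[C@H]3C)=C1O | target

**Totals**

Total step count: 9. Longest linear sequence: 9 (steps 1 to 9; compound 14 is drawn on in both step 7 and step 9).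

**Steps most likely to fail**

Step 3. The cationic intermediate of the stepwise cycloaddition may be intercepted by the ester carbonyl or suffer a hydride shift from the adjacent methine, or the branched alkyne may react too slowly. The fallback sets out from 3 and returns at 5. Alkyne 3 would be treated with chloro(methyl)ketene generated in the flask from 2,2-dichloropropanoyl chloride and Zn–Cu couple (Et2O, 1,2-dimethoxyethane). This haloketene–alkyne [2+2] cycloaddition has the same regiochemistry and should give (2R,3S)-3-(4-chloro-4-methyl-3-oxocyclobut-1-en-1-yl)butan-2-yl 4-nitrobenzoate F1. Reductive dechlorination with zinc dust, AcOH and TMEDA in EtOH should then give 5.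

Step 6. The orthoformate may formylate C7 intermolecularly or link two rings through one carbon before the intramolecular ring closure takes place. The fallback sets out from 11 and returns at 13. Oxa-Pictet–Spengler cyclisation of 11 with dimethoxymethane (p-TsOH, toluene, 60 °C) should give (3R,4S)-8-ethoxy-3,4,5-trimethyl-3,4-dihydro-1H-isochromen-6-ol F2. Dehydrogenation with DDQ in 1,4-dioxane (hydride abstraction from C1, para to the free phenol) should then give quinone methide 13, which is hydrolysed to 14 as in step 6.

Step 9. The aminomethyl group may be transferred to 14 by retro-Mannich exchange, which scrambles the partners into symmetric dimers, or the liberated amine may add reversibly at C1 of the quinone methide. The fallback sets out from 15 and 14 and returns at 18. Vilsmeier–Haack formylation of 15 (POCl3, DMF; then aq NaOAc) at its only free position should give (3R,4S)-6,8-dihydroxy-3,4,5-trimethyl-3,4-dihydro-1H-isochromene-7-carbaldehyde F3. A three-component reductive alkylation of 14 with F3 and Hantzsch ester (cat. L-proline, CH2Cl2, rt) would proceed by Knoevenagel condensation to (3R,4S)-7-{[(3R,4S)-6,8-dihydroxy-3,4,5-trimethyl-3,4-dihydro-1H-isochromen-7-yl]methylidene}-3,4,5-trimethyl-3,4-dihydroisochromene-6,8-dione F4 (not isolated). Conjugate transfer hydrogenation of F4 should give 18.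

**Further compounds**

F1 | step 3 | (2R,3S)-3-(4-chloro-4-methyl-3-oxocyclobut-1-en-1-yl)butan-2-yl 4-nitrobenzoate | O=C(O[C@H](C)[C@H](C1=CC(=O)C1(C)Cl)C)c1ccc(cc1)[N+](=O)[O-]
F2 | step 6 | (3R,4S)-8-ethoxy-3,4,5-trimethyl-3,4-dihydro-1H-isochromen-6-ol | CCOc1cc(O)c(C)c2c1CO[C@H](C)[C@H]2C
F3 | step 9 | (3R,4S)-6,8-dihydroxy-3,4,5-trimethyl-3,4-dihydro-1H-isochromene-7-carbaldehyde | O=Cc1c(O)c(C)c2c(c1O)CO[C@H](C)[C@H]2C
F4 | step 9 | (3R,4S)-7-{[(3R,4S)-6,8-dihydroxy-3,4,5-trimethyl-3,4-dihydro-1H-isochromen-7-yl]methylidene}-3,4,5-trimethyl-3,4-dihydroisochromene-6,8-dione | CC1=C2C(=CO[C@H](C)[C@H]2C)C(=O)C(=Cc2c(O)c(C)c3c(c2O)CO[C@H](C)[C@H]3C)C1=O
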